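**Retrosynthetic overview**
1. The target comes from stereoretentive C7–B oxidation of a 14-membered allylboronate. That boronate arises when alkenyl carbon C8 shifts from boron to C7 with loss of N2 inside a 15-membered cyclic boronate (ring contraction 15 to 14). The cyclic boronate closes from an acyclic C7-diazo/C8-boronate chain. This is the only ring and it forms last, so the 7-OH appears free beside both acetates.
2. The open chain is cut at C1–C2: anti-selective, phosphoric-acid-catalysed allylboration of a C2–C7/C18 enal with an E-allylboronate sets C1 and C2.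
3. The allylboronate (C8–C17, C19, C20) comes from pent-4-ynal, two isopropenyl Grignard units and trimethyl orthoacetate. Johnson–Claisen sets 11E, the alkyne becomes the 2-boryl-1-alkene, and the allylic alcohol becomes the allylboronate.
4. The enal comes from but-2-yne-1,4-diol and a C3 acetal Grignard. Anti-carbomagnesiation sets the C3=C4 geometry, and an internal O18–C7 acetal tells the two allylic alcohols apart.

**Assumptions**
- Cembrane numbering is used for advanced compounds. C1 bears isopropenyl (C15–C17), C2 bears the secondary acetate, C3=C4 carries C18 (CH2OAc), C7 is the free carbinol, C8=C19 is the exocyclic methylene, and C11=C12 carries C20 (CH3). The target is then (1R,2S,3E,7R,11E).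
- The sense of induction of the binaphthol boronate in step 11 must be established by trial, and the ligand enantiomer that gives 7R is used.

**Step 1**
Reactants: 1 pent-4-ynal; 2 isopropenylmagnesium bromide
Product: 3 2-methylhept-1-en-6-yn-3-ol (racemic)
Conditions: 2 (1.1 equiv), THF, −78 to 0 °C; H2O quench
Reagents that add atoms: none
Why: Grignard 1,2-addition to the aldehyde is far faster than alkyne deprotonation at −78 °C, and the racemic carbinol centre is erased in step 2.

**Step 2**
Reactants: 3 2-methylhept-1-en-6-yn-3-ol; 4 trimethyl orthoacetate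
Product: 6 methyl (4E)-4-methylnon-4-en-8-ynoate, via ketene acetal 5 (not isolated)
Conditions: 4 (6 equiv), EtCO2H (5 mol %), 110 to 140 °C, MeOH distilled off
Reagents that add atoms: none
Why: The Johnson–Claisen orthoester rearrangement runs through a chair transition state with the homopropargyl chain equatorial, which gives the E C11=C12 alkene (at least 95:5) and adds C14 and C1.

**Step 3**
Reactants: 6 methyl (4E)-4-methylnon-4-en-8-ynoate; 2 isopropenylmagnesium bromide
Product: 9 (6E)-2,6-dimethylundeca-1,6-dien-10-yn-3-ol (racemic), via aluminium hemiacetal 7 (not isolated), via aldehyde 8 (not isolated)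
Conditions: i-Bu2AlH (1.05 equiv), CH2Cl2, −78 °C, 1 h; then 2 (2.5 equiv), −78 to 0 °C; aq potassium sodium tartrate
Reagents that add atoms: none
Why: In this one-pot ester half-reduction/Grignard addition the hemiacetal is stable at −78 °C and releases the aldehyde only as the Grignard traps it, and the racemic carbinol centre is erased in step 5.

**Step 4**
Reactants: 9 (6E)-2,6-dimethylundeca-1,6-dien-10-yn-3-ol
Product: 11 (6E)-2,6-dimethyl-10-(pinacolatoboryl)undeca-1,6,10-trien-3-ol (racemic), via alpha-vinylalane 10 (not isolated)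
Conditions: NiCl2(dppp) (3 mol %), i-Bu2AlH (2.4 equiv), THF, 0 to 23 °C; then MeOBpin (3 equiv), 0 to 60 °C; aq potassium sodium tartrate
Reagents that add atoms: 2-methoxy-4,4,5,5-tetramethyl-1,3,2-dioxaborolane (MeOBpin), COB1OC(C)(C)C(C)(C)O1
Why: Nickel-catalysed alpha-selective (Markovnikov) hydroalumination of the terminal alkyne followed by Al-to-B exchange places boron on C8, since the first hydride equivalent only deprotonates the alcohol and the 1,1-di- and trisubstituted alkenes are inert.

**Step 5**
Reactants: 11 (6E)-2,6-dimethyl-10-(pinacolatoboryl)undeca-1,6,10-trien-3-ol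
Product: 12 (2E,6E)-2,6-dimethylundeca-2,6,10-triene-1,10-diyl bis(pinacol boronate)
Conditions: [Pd(MeCN)4](BF4)2 (5 mol %), B2pin2 (1.5 equiv), DMSO/MeOH 1:1, 40 °C
Reagents that add atoms: bis(pinacolato)diboron, CC1(C)OB(OC1(C)C)B1OC(C)(C)C(C)(C)O1
Why: Palladium-catalysed direct borylation of an allylic alcohol goes through the syn pi-allylpalladium species, so boron lands on the free terminus C16 and the linear E-allylboronate forms, while the alkenyl boronate does not transmetalate without base.

**Step 6**
Reactants: 13 2-(2-bromoethyl)-1,3-dioxolane; 14 but-2-yne-1,4-diol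
Product: 17 2-[(3E)-6-methoxyoxan-3-ylidene]ethan-1-ol (racemic at the acetal carbon), via Grignard reagent 15 (not isolated), via dioxolane diol 16 (not isolated)
Conditions: 13, Mg, THF, 25 °C; then 14 (0.29 equiv), CuI (10 mol %), THF, 0 to 25 °C, 16 h; H2O quench, extract; crude, camphorsulfonic acid (5 mol %), MeOH, 0 to 23 °C
Reagents that add atoms: methanol, CO
Why: Copper-catalysed anti-carbomagnesiation of the propargylic alkoxide through a five-membered oxamagnesacycle puts C5 cis to C2 and C18 trans to C2, and acid-catalysed transacetalisation then closes only the six-membered O18–C7 acetal (the seven-membered alternative from O2 is disfavoured), which leaves the C2 alcohol free.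

**Step 7**
Reactants: 17 2-[(3E)-6-methoxyoxan-3-ylidene]ethan-1-ol
Product: 18 (2E)-(6-methoxyoxan-3-ylidene)acetaldehyde
Conditions: MnO2 (15 equiv), CH2Cl2, 23 °C
Reagents that add atoms: none
Why: MnO2 allylic oxidation is neutral, so the alkene geometry and the acetal are untouched.

**Step 8**
Reactants: 12 (2E,6E)-2,6-dimethylundeca-2,6,10-triene-1,10-diyl bis(pinacol boronate); 18 (2E)-(6-methoxyoxan-3-ylidene)acetaldehyde
Product: 20 (1R,2S)-seco alcohol (C2 carbinol between the (E)-(6-methoxyoxan-3-ylidene)methyl group and C1 bearing isopropenyl plus the (3E)-3-methyl-7-(pinacolatoboryl)octa-3,7-dien-1-yl chain), via O-boryl adduct 19 (not isolated)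
Conditions: (R)-TRIP [(R)-3,3'-bis(2,4,6-triisopropylphenyl)binaphthyl hydrogen phosphate] (10 mol %), 4 Å MS, toluene, −30 °C, 48 h; aq NaHCO3
Reagents that add atoms: none
Why: Chiral phosphoric-acid-catalysed allylboration proceeds through a closed chair transition state in which the E-boronate gives the anti C1/C2 pair and the (R)-acid directs attack to the Re face of the enal, giving (1R,2S), while only the allylic boronate reacts and both acetal epimers converge in step 9.

**Step 9**
Reactants: 20 (1R,2S)-seco alcohol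
Product: 21 (1R,2S)-seco 2,18-diol with C7 as (E)-N-[2-(trifluoromethyl)phenylsulfonyl]hydrazone and C8 as alkenylboronic acid
Conditions: 2-(CF3)C6H4SO2NHNH2 (1.1 equiv), MeB(OH)2 (10 equiv), 0.1 mol/L aq HCl/MeCN 1:1, 23 °C; evaporate
Reagents that add atoms: 2-(trifluoromethyl)benzenesulfonohydrazide, NNS(=O)(=O)c1ccccc1C(F)(F)F; methylboronic acid (hands its two OH groups to boron), CB(O)O
Why: Two acid-catalysed exchange equilibria run side by side, acetal-to-sulfonylhydrazone condensation (driven by hydrazone stability) and boronate transesterification onto methylboronic acid (driven by evaporation of MeBpin), and at this acidity the alkenes and the allylic alcohol survive.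

**Step 10**
Reactants: 21 (1R,2S)-seco 2,18-diol hydrazone boronic acid
Product: 22 (1R,2S)-seco 2,18-diacetate hydrazone boronic acid
Conditions: Ac2O (3 equiv), pyridine, DMAP (2 mol %), CH2Cl2, 0 °C; aq work-up
Reagents that add atoms: acetic anhydride, CC(=O)OC(C)=O
Why: In this standard O-acetylation with pyridine as the only base the sulfonylhydrazone N–H stays protonated and non-nucleophilic, and any boron mixed anhydride reverts to B(OH)2 on aqueous work-up.

**Step 11**
Reactants: 22 (1R,2S)-seco 2,18-diacetate hydrazone boronic acid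
Product: 28 (1R,2S,3E,7R,11E)-2,18-diacetoxycembra-3,8(19),11,15-tetraen-7-ol, via BINOL boronate 23 (not isolated), via sodium hydrazonide 24 (not isolated), via diazoalkane 25 (not isolated), via cyclic boronate 26 (not isolated), via macrocyclic allylboronate 27 (not isolated)
Conditions: a) 3,3'-Br2-BINOL (1.05 equiv) of the handedness that delivers the (7R)-alcohol, 4 Å MS, toluene, 23 °C; b) NaN(SiMe3)2 (1.0 equiv), −78 °C; c) cold solution added over 12 h to toluene at 40 °C (final 1 mmol/L); d) 30% H2O2, pH 7 phosphate buffer, THF, 0 °C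
Reagents that add atoms: hydrogen peroxide, OO
Why: Proposed new method: this is a macrocyclising diazo–boronate homologation in which salt 24 loses sulfinate at 40 °C to give the unstabilised diazoalkane 25, whose nucleophilic carbon C7 adds to the Lewis-acidic aryloxy boronate at the far chain end (slow addition favours the 15-membered cyclic boronate 26 over oligomers), after which alkenyl carbon C8 migrates from boron to C7 anti-periplanar to the departing N2, an irreversible non-pericyclic 1,2-metallate shift that forms C7–C8 and contracts the ring to the 14-membered carbocycle 27; the C2-symmetric binaphthol on boron discriminates between the two diastereomeric ate complexes and so sets C7 as R, and stereoretentive C–B oxidation releases the free 7-OH beside intact acetates; the closest known reaction types are the metal-free coupling of sulfonylhydrazone-derived diazoalkanes with alkenylboronic acids and the BINOL-controlled asymmetric homologation of alkenylboronic acids with stabilised diazomethanes, neither of which has been run intramolecularly, for a macrocycle, or with an unstabilised alkyl diazo compound.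

**Compound list**
1 | pent-4-ynal | C#CCCC=O | starting material
2 | isopropenylmagnesium bromide | CC(=C)[Mg]Br | starting material
3 | 2-methylhept-1-en-6-yn-3-ol (racemic) | C=C(C)C(O)CCC#C | intermediate
4 | trimethyl orthoacetate | CC(OC)(OC)OC | starting material
5 | 3-[(1-methoxyethenyl)oxy]-2-methylhept-1-en-6-yne (ketene acetal) | C=C(OC)OC(CCC#C)C(C)=C | intermediate
6 | methyl (4E)-4-methylnon-4-en-8-ynoate | COC(=O)CC/C(C)=C/CCC#C | intermediate
7 | diisobutylaluminium hemiacetal of 6 | COC(CC/C(C)=C/CCC#C)O[Al](CC(C)C)CC(C)C | intermediate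
8 | (4E)-4-methylnon-4-en-8-ynal | O=CCC/C(C)=C/CCC#C | intermediate
9 | (6E)-2,6-dimethylundeca-1,6-dien-10-yn-3-ol (racemic) | C=C(C)C(O)CC/C(C)=C/CCC#C | intermediate
10 | diisobutylaluminium alkoxide of 9 with a diisobutylalumanyl group on C10 (alpha-vinylalane) | C=C(C)C(CC/C(C)=C/CCC(=C)[Al](CC(C)C)CC(C)C)O[Al](CC(C)C)CC(C)C | intermediate
11 | (6E)-2,6-dimethyl-10-(4,4,5,5-tetramethyl-1,3,2-dioxaborolan-2-yl)undeca-1,6,10-trien-3-ol (racemic) | C=C(C)C(O)CC/C(C)=C/CCC(=C)B1OC(C)(C)C(C)(C)O1 | intermediate
12 | 2,2'-[(2E,6E)-2,6-dimethylundeca-2,6,10-triene-1,10-diyl]bis(4,4,5,5-tetramethyl-1,3,2-dioxaborolane) | CC1(C)OB(C/C(C)=C/CC/C(C)=C/CCC(=C)B2OC(C)(C)C(C)(C)O2)OC1(C)C | intermediate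
13 | 2-(2-bromoethyl)-1,3-dioxolane | BrCCC1OCCO1 | starting material
14 | but-2-yne-1,4-diol | OCC#CCO | starting material
15 | [2-(1,3-dioxolan-2-yl)ethyl]magnesium bromide | Br[Mg]CCC1OCCO1 | intermediate
16 | (2E)-2-[2-(1,3-dioxolan-2-yl)ethyl]but-2-ene-1,4-diol | OC/C=C(/CO)CCC1OCCO1 | intermediate
17 | 2-[(3E)-6-methoxyoxan-3-ylidene]ethan-1-ol (acetal carbon racemic) | OC/C=C1/COC(OC)CC1 | intermediate
18 | (2E)-(6-methoxyoxan-3-ylidene)acetaldehyde (acetal carbon racemic) | O=C/C=C1/COC(OC)CC1 | intermediate
19 | O-(pinacolatoboryl) ether of 20 | C=C(B1OC(C)(C)C(C)(C)O1)CC/C=C(\C)CC[C@H](C(=C)C)[C@@H](OB1OC(C)(C)C(C)(C)O1)/C=C1/COC(OC)CC1 | intermediate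
20 | (1R,2S)-seco alcohol: 2-OH, O18–C7 cyclic methyl acetal (both epimers), 3E, 11E, C8 alkenyl pinacol boronate | C=C(B1OC(C)(C)C(C)(C)O1)CC/C=C(\C)CC[C@H](C(=C)C)[C@@H](O)/C=C1/COC(OC)CC1 | intermediate
21 | (1R,2S)-seco 2,18-diol, C7 (E)-2-(trifluoromethyl)benzenesulfonylhydrazone, C8 alkenylboronic acid | C=C(B(O)O)CC/C=C(\C)CC[C@H](C(=C)C)[C@@H](O)/C=C(/CO)CC/C=N/NS(=O)(=O)c1ccccc1C(F)(F)F | intermediate
22 | 2,18-diacetate of 21 | C=C(B(O)O)CC/C=C(\C)CC[C@H](C(=C)C)[C@@H](OC(C)=O)/C=C(/COC(C)=O)CC/C=N/NS(=O)(=O)c1ccccc1C(F)(F)F | intermediate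
23 | 3,3'-dibromo-1,1'-bi-2-naphthol boronate of 22 (single axial configuration, not expressible in SMILES) | C=C(B1Oc2c(Br)cc3ccccc3c2-c2c(O1)c(Br)cc3ccccc23)CC/C=C(\C)CC[C@H](C(=C)C)[C@@H](OC(C)=O)/C=C(/COC(C)=O)CC/C=N/NS(=O)(=O)c1ccccc1C(F)(F)F | intermediate
24 | sodium salt of 23 (N-deprotonated hydrazone) | C=C(B1Oc2c(Br)cc3ccccc3c2-c2c(O1)c(Br)cc3ccccc23)CC/C=C(\C)CC[C@H](C(=C)C)[C@@H](OC(C)=O)/C=C(/COC(C)=O)CC/C=N/[N-]S(=O)(=O)c1ccccc1C(F)(F)F.[Na+] | intermediate
25 | C7 diazoalkane with the C8 binaphthol boronate | C=C(B1Oc2c(Br)cc3ccccc3c2-c2c(O1)c(Br)cc3ccccc23)CC/C=C(\C)CC[C@H](C(=C)C)[C@@H](OC(C)=O)/C=C(/COC(C)=O)CCC=[N+]=[N-] | intermediate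
26 | 15-membered cyclic boronate zwitterion (ring C1–C14 plus B; C7 bears N2+, 7S) | C=C1CC/C=C(\C)CC[C@H](C(=C)C)[C@@H](OC(C)=O)/C=C(/COC(C)=O)CC[C@@H]([N+]#N)[B-]12Oc3c(Br)cc4ccccc4c3-c3c(O2)c(Br)cc4ccccc34 | intermediate
27 | 14-membered (1R,2S,7R)-allylboronate (binaphthol boronate on C7) | C=C1CC/C=C(\C)CC[C@H](C(=C)C)[C@@H](OC(C)=O)/C=C(/COC(C)=O)CC[C@H]1B1Oc2c(Br)cc3ccccc3c2-c2c(O1)c(Br)cc3ccccc23 | intermediate
28 | (1R,2S,3E,7R,11E)-2,18-diacetoxycembra-3,8(19),11,15-tetraen-7-ol | C=C1CC/C=C(\C)CC[C@H](C(=C)C)[C@@H](OC(C)=O)/C=C(/COC(C)=O)CC[C@H]1O | target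

**Step count**
- Total steps: 11.
- Longest linear sequence: 9 (steps 1–5 and 8–11).

**Three steps most likely to fail**

Step 11 (the new ring-contractive macrocyclisation). The main risks are oligomerisation, 1,2-hydride shift or dipolar cycloaddition of the diazoalkane, and weak control at C7. The fallback uses known chemistry, sets out from 22 and comes back at 28. Hydrazone exchange with aqueous glyoxylic acid in THF frees the seco aldehyde boronic acid F1. N-Iodosuccinimide in MeCN at 0 °C (ipso-iododeboronation) gives the seco 2-iodo-1-alkene aldehyde F2. A Nozaki–Hiyama–Kishi macrocyclisation then closes C7–C8 directly to 28, using CrCl2 (4 equiv), NiCl2 (1 mol %), a chiral oxazoline–sulfonamide ligand and Et3N in THF at 2 mmol/L. The acetates are tolerated, and the ligand biases the carbinol toward 7R.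

Step 6 (carbomagnesiation with a thermally fragile acetal Grignard on a poorly soluble dialkoxide). The fallback sets out from 14 and comes back at 16. Trans-hydroalumination with NaAlH2(OCH2CH2OMe)2 in THF followed by I2 gives (Z)-2-iodobut-2-ene-1,4-diol F3. Hydroboration of commercial 2-vinyl-1,3-dioxolane with 9-BBN-H gives B-[2-(1,3-dioxolan-2-yl)ethyl]-9-borabicyclo[3.3.1]nonane F4. A B-alkyl Suzuki–Miyaura coupling of the two (PdCl2(dppf), Cs2CO3, DMF/THF/H2O, 40 °C) retains the alkene geometry and delivers 16. The acid/MeOH treatment of step 6 then takes 16 on to 17.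

Step 8 (a hindered trisubstituted allylboronate with a beta,beta-disubstituted enal; any Z-boronate carried over from step 5 would give the syn isomer). The fallback sets out from 11, bypasses 12 and comes back at 20. SOCl2 in Et2O at 0 °C transposes the alcohol to the primary (2E,6E)-allylic chloride F5. A chromium-mediated asymmetric allylation of 18 then gives 20 after aqueous work-up, using CrCl2 (3 equiv), a chiral oxazoline–sulfonamide ligand and Et3N in THF at 0 °C. The reaction runs through the equilibrating allylchromium species, so it is anti-selective whatever the halide geometry.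

**Further compounds**
F1 | step 11 | (1R,2S)-seco 2,18-diacetate with C7 aldehyde and C8 alkenylboronic acid | C=C(B(O)O)CC/C=C(\C)CC[C@H](C(=C)C)[C@@H](OC(C)=O)/C=C(/COC(C)=O)CCC=O
F2 | step 11 | (1R,2S)-seco 2,18-diacetate with C7 aldehyde and C8 2-iodo-1-alkene | C=C(I)CC/C=C(\C)CC[C@H](C(=C)C)[C@@H](OC(C)=O)/C=C(/COC(C)=O)CCC=O
F3 | step 6 | (Z)-2-iodobut-2-ene-1,4-diol | OC/C=C(/CO)I
F4 | step 6 | B-[2-(1,3-dioxolan-2-yl)ethyl]-9-borabicyclo[3.3.1]nonane | C(CC1OCCO1)B1C2CCCC1CCC2
F5 | step 8 | 2-[(6E,10E)-11-chloro-6,10-dimethylundeca-1,6,10-trien-2-yl]-4,4,5,5-tetramethyl-1,3,2-dioxaborolane | ClC/C(C)=C/CC/C(C)=C/CCC(=C)B1OC(C)(C)C(C)(C)O1
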